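The rate constants were drawn at random within sensible limits; no experiment stands behind them.

Count protons first.

    electrophile + nucleophile → acid set free + target (k1 = 2.67 /M/s)
    nucleophile + acid set free ⇌ protonated nucleophile, settled at all times (K2 = 40200 /M)
    acid set free + free base ⇌ salt of the base, settled at all times (K3 = 1.3 × 10⁶ /M)
    target ⇌ isomer of the product (K4 = 1.3, k4 = 0.0391 /s)

common to all: electrophile 0.050 M; protonated nucleophile 1.10 equiv; time 25 s

| run | free base |
|---|---|
| amber | 1.10 equiv |
| red | 2.20 equiv |
| blue | 4.40 equiv |

1. which of these there is most of at the end, counted by the electrophile in it, amber (electrophile / isomer of the product / target)
2. which of these there is most of at the end, counted by the electrophile in it, red (electrophile / isomer of the product / target)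
3. which of these there is most of at the end, counted by the electrophile in it, blue (electrophile / isomer of the product / target)
4. how much there is at the end of the one of these that leads, in percent of the electrophile charged: amber
5. how much there is at the end of the one of these that leads, in percent of the electrophile charged: red
6. how much there is at the end of the one of these that leads, in percent of the electrophile charged: blue

The two proton constants need little accuracy: free base binds acid more strongly than nucleophile does, by a factor of 32.3, and neither constant enters the balance below. The constants of step four divide product between target and isomer of the product; electrophile does not stand in that step. The rate constant sets a clock of 7.49 s, shorter than the time, so an error in it moves a flask that runs freely, far less one that stalls. The equivalents of free base must be known well: each equivalent moves the stall by 50.0% of the electrophile charged.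

Counting protons and nucleophile gives, at each moment, free nucleophile plus free base minus acid set free equal to the charged free base minus twice the turnover. Dividing the loss of that sum by the loss of electrophile removes time: the ratio is two. The sum reaches zero at the proton ceiling, 55.0%, the conversion equal to half the equivalents of free base. Past it the sum is negative, with free acid standing, and the ceiling is soft.

My reckoning: equal second-order consumption gives 76.9% conversion, above amber's ceiling but below those of red, 110%, and blue, 220%. Product aged 17.5 s relaxes at 0.0692 /s and stays 60.3% target. Amber then leads with electrophile at 45.0%. Red leads with target at 46.4%, and blue with target at 46.4%.

The forecast says electrophile at 46.4% for amber, target at 48.8% for red and target at 49.6% for blue, higher than my figure for red. Its ground for amber: “Conversion therefore stalls near 0.0275 M, or 55%”.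

The simulation gives electrophile at 46.4% in amber, target at 48.7% in red and target at 49.6% in blue. Amber's conversion, 53.6%, stands just under its ceiling of 55.0%, with 0.195% of its free base, the limiting reagent, left. The main reason for the gap in electrophile between blue and amber is the difference in equivalents of free base: blue reads 19.0%, and with amber's equivalents it reads 46.4%. Red, whose ceiling of 110% lies above the whole electrophile charged, keeps 16% of its free base and ends with 20% electrophile.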